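**Retrosynthetic overview**

1. Oxepane: the C3–O–C16 ether bond is closed last, by displacement of a primary C16 triflate by the tertiary C3 hydroxyl.
2. Oxonene: C6=C7 by ring-closing metathesis of the two side chains held cis on the tetrahydrofuran.
3. Tetrahydrofuran: C9–O and C9–C10 in one condensation of the C2 alcohol and the enol carbamate with a methallyl acetal, which also frees the C11 ketone.
4. Key bond C1–C2: a titanated, fully substituted cyclohex-2-enyl carbamate acts as the homoenolate (d3 synthon) of the C11 ketone and adds to an α-silyloxy aldehyde, setting C1 and C2.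
5. Cyclohexene by organocatalytic Michael/aldol annulation; ring order: cyclohexene, tetrahydrofuran, oxonene, oxepane.

Assumption: asbestinin (cladiellane) numbering C1–C16 is used (C16 = OCH2, C15 = CH(CH3)); the SMILES is read as 1S,2S,3S,9S,10R,11R,12R,14S,15R with a 6Z alkene; commercial solutions of the two Grignard reagents and (R)-2-methylglycidol count as starting materials.

**Route**

Step 1
Reactants: 1 methyl (S)-3-hydroxy-2-methylpropanoate
Product: 2 methyl (S)-2-methyl-3-[(triisopropylsilyl)oxy]propanoate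
Conditions: iPr3SiCl, imidazole, DMF, rt
Reagents that add atoms: chlorotriisopropylsilane, CC(C)[Si](Cl)(C(C)C)C(C)C
Why: Imidazole-promoted O-silylation masks the future C16 oxygen with a group that survives base, organolithium and Lewis-acid steps, and no stereocenter is touched.

Step 2
Reactants: 2 methyl (S)-2-methyl-3-[(triisopropylsilyl)oxy]propanoate
Product: 3 (S)-2-methyl-3-[(triisopropylsilyl)oxy]propanal
Conditions: iBu2AlH, CH2Cl2, −78 °C; aq. KNaC4H4O6
Reagents that add atoms: none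
Why: Partial ester reduction stops at the tetrahedral aluminate at −78 °C and releases the aldehyde on work-up without epimerising the α-stereocenter.

Step 3
Reactants: 3 (S)-2-methyl-3-[(triisopropylsilyl)oxy]propanal
Product: 5 (R)-3-methyl-4-[(triisopropylsilyl)oxy]butanal, via enol ether 4 (not isolated)
Conditions: MeOCH2PPh3Cl, KN(SiMe3)2, THF, 0 °C; then 3, −78 → 0 °C; then 2 M aq. HCl, THF, rt
Reagents that add atoms: (methoxymethyl)triphenylphosphonium chloride, [Cl-].COC[P+](c1ccccc1)(c1ccccc1)c1ccccc1; water, O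
Why: Wittig methoxymethylenation followed by enol ether hydrolysis is a one-carbon homologation that moves the C15 stereocenter to the non-epimerisable β-position.

Step 4
Reactants: 5 (R)-3-methyl-4-[(triisopropylsilyl)oxy]butanal; 6 but-3-en-2-one
Product: 8 (R)-4-[(R)-1-[(triisopropylsilyl)oxy]propan-2-yl]cyclohex-2-en-1-one, via keto aldehyde 7 (not isolated)
Conditions: 6 (1.5 equiv), (S)-α,α-diphenylprolinol trimethylsilyl ether (5 mol%), ethyl 3,4-dihydroxybenzoate (20 mol%), neat, 4 °C; then KOH, nBu4NOH (aq.), Et2O/THF, reflux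
Reagents that add atoms: none
Why: Enamine-catalysed Michael addition, in which the diarylprolinol silyl ether shields one enamine face and sets C14 under catalyst control, is followed by base-mediated intramolecular aldol condensation (Robinson-type annulation).

Step 5
Reactants: 8 (R)-4-[(R)-1-[(triisopropylsilyl)oxy]propan-2-yl]cyclohex-2-en-1-one
Product: 10 (4R,6R)-6-methyl-4-[(R)-1-[(triisopropylsilyl)oxy]propan-2-yl]cyclohex-2-en-1-one, via lithium dienolate 9 (not isolated)
Conditions: LiN(iPr)2, THF, −78 °C; MeI, −78 → −40 °C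
Reagents that add atoms: iodomethane, CI
Why: Kinetic α′-enolate alkylation, in which axial attack anti to the pseudo-equatorial C4 side chain sets C12 with the methyl group trans to the side chain (the axial, kinetic epimer).

Step 6
Reactants: 10 (4R,6R)-6-methyl-4-[(R)-1-[(triisopropylsilyl)oxy]propan-2-yl]cyclohex-2-en-1-one
Product: 11 (1R,4R,6R)-6-methyl-4-[(R)-1-[(triisopropylsilyl)oxy]propan-2-yl]cyclohex-2-en-1-ol
Conditions: NaBH4, CeCl3·7H2O, MeOH, −78 → −40 °C
Reagents that add atoms: none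
Why: Luche 1,2-reduction in which hydride attacks axially and anti to the axial C6 methyl group, giving the alcohol cis to the methyl group and trans to the C4 side chain.

Step 7
Reactants: 11 (1R,4R,6R)-6-methyl-4-[(R)-1-[(triisopropylsilyl)oxy]propan-2-yl]cyclohex-2-en-1-ol
Product: 12 (1R,4R,6R)-6-methyl-4-[(R)-1-[(triisopropylsilyl)oxy]propan-2-yl]cyclohex-2-en-1-yl N,N-diisopropylcarbamate
Conditions: iPr2NCOCl, pyridine, DMAP (cat.), 90 °C
Reagents that add atoms: N,N-diisopropylcarbamoyl chloride, CC(C)N(C(C)C)C(Cl)=O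
Why: O-Carbamoylation installs the directing and carbanion-stabilising group for α-lithiation with the carbinol configuration unchanged.

Step 8
Reactants: 13 (R)-(2-methyloxiran-2-yl)methanol; 14 allylmagnesium chloride
Product: 15 (S)-2-methylhex-5-ene-1,2-diol
Conditions: 14 (3 equiv), CuI (10 mol%), THF, −40 → 0 °C; aq. NH4Cl
Reagents that add atoms: none
Why: Copper-catalysed SN2 opening of the 2,2-disubstituted epoxide at its CH2 terminus leaves the quaternary C3 stereocenter untouched.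

Step 9
Reactants: 15 (S)-2-methylhex-5-ene-1,2-diol
Product: 16 (S)-2-methyl-1,2-bis[(triethylsilyl)oxy]hex-5-ene
Conditions: Et3SiOTf (2.5 equiv), 2,6-lutidine, CH2Cl2, −78 → 0 °C
Reagents that add atoms: triethylsilyl trifluoromethanesulfonate, CC[Si](CC)(CC)OS(=O)(=O)C(F)(F)F
Why: Exhaustive silylation with the silyl triflate protects the hindered tertiary alcohol, and the primary silyl ether is unmasked oxidatively in the next step.

Step 10
Reactants: 16 (S)-2-methyl-1,2-bis[(triethylsilyl)oxy]hex-5-ene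
Product: 17 (S)-2-methyl-2-[(triethylsilyl)oxy]hex-5-enal
Conditions: (COCl)2, DMSO, CH2Cl2, −78 → −40 °C; Et3N, −78 °C → rt
Reagents that add atoms: none
Why: Swern oxidation of a primary triethylsilyl ether, in which the chlorosulfonium salt desilylates only the unhindered primary ether and the alkoxysulfonium ion collapses to the aldehyde, which has no α-hydrogen and cannot epimerise.

Step 11
Reactants: 18 (2-methylallyl)magnesium chloride; 19 triethyl orthoformate
Product: 20 4,4-diethoxy-2-methylbut-1-ene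
Conditions: THF, reflux; aq. NH4Cl
Reagents that add atoms: none
Why: Bodroux–Chichibabin-type substitution of one ethoxy group of the orthoformate by the allylic Grignard reagent gives the acetal of the otherwise unstable β,γ-unsaturated aldehyde.

Step 12
Reactants: 12 (1R,4R,6R)-6-methyl-4-[(R)-1-[(triisopropylsilyl)oxy]propan-2-yl]cyclohex-2-en-1-yl N,N-diisopropylcarbamate; 17 (S)-2-methyl-2-[(triethylsilyl)oxy]hex-5-enal
Product: 23 (3S,4S,6R)-3-[(1S,2S)-1-hydroxy-2-methyl-2-[(triethylsilyl)oxy]hex-5-en-1-yl]-6-methyl-4-[(R)-1-[(triisopropylsilyl)oxy]propan-2-yl]cyclohex-1-en-1-yl N,N-diisopropylcarbamate, via lithiated carbamate 21 (not isolated), via allyltitanium triisopropoxide 22 (not isolated)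
Conditions: sBuLi, TMEDA, Et2O, −78 °C; ClTi(OiPr)3, −78 °C; 17, −78 °C; aq. NH4Cl
Reagents that add atoms: none
Why: Hoppe homoaldol reaction, in which the pseudo-axial α-hydrogen is removed with retention, Li-to-Ti exchange goes with inversion, and the allyltitanium (a d3 homoenolate of the C11 ketone) adds at its γ-carbon through a cyclic syn-SE′ transition state on the face anti to the C14 side chain (sets C1) with the aldehyde substituent turned away from the ring, giving the anti adduct known for titanated cyclohex-2-enyl carbamates (sets C2).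

Step 13
Reactants: 23 (3S,4S,6R)-3-[(1S,2S)-1-hydroxy-2-methyl-2-[(triethylsilyl)oxy]hex-5-en-1-yl]-6-methyl-4-[(R)-1-[(triisopropylsilyl)oxy]propan-2-yl]cyclohex-1-en-1-yl N,N-diisopropylcarbamate; 20 4,4-diethoxy-2-methylbut-1-ene
Product: 24 (1S,3S,3aR,5R,7S,7aS)-5-methyl-3-(2-methylallyl)-1-[(S)-2-[(triethylsilyl)oxy]hex-5-en-2-yl]-7-[(R)-1-[(triisopropylsilyl)oxy]propan-2-yl]hexahydroisobenzofuran-4(1H)-one
Conditions: 20 (1.5 equiv), BF3·OEt2 (2 equiv), Et2O, −78 → −30 °C; aq. NaHCO3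
Reagents that add atoms: none
Why: Lewis-acid-mediated condensation in which the C2 hydroxyl and the acetal give an (E)-oxocarbenium ion that the enol carbamate captures intramolecularly (Mukaiyama/Prins-type five-ring closure) on the face of the C1–C2 bond, giving the cis-fused tetrahydrofuran with the C9 chain cis to the C2 chain (sets C9 and C10) and freeing the C11 ketone.

Step 14
Reactants: 24 (1S,3S,3aR,5R,7S,7aS)-5-methyl-3-(2-methylallyl)-1-[(S)-2-[(triethylsilyl)oxy]hex-5-en-2-yl]-7-[(R)-1-[(triisopropylsilyl)oxy]propan-2-yl]hexahydroisobenzofuran-4(1H)-one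
Product: 26 (1S,3S,3aR,4R,5R,7S,7aS)-5-methyl-3-(2-methylallyl)-1-[(S)-2-[(triethylsilyl)oxy]hex-5-en-2-yl]-7-[(R)-1-[(triisopropylsilyl)oxy]propan-2-yl]octahydroisobenzofuran-4-yl acetate, via lithium alkoxide 25 (not isolated)
Conditions: LiBH(sBu)3, THF, −78 °C; then Ac2O, DMAP, −78 °C → rt
Reagents that add atoms: acetic anhydride, CC(=O)OC(C)=O
Why: Hydride reduction from the convex face of the cis-fused bicycle, anti to the axial C12 methyl group and the C10–C9 bond, gives the 11R alkoxide (oxygen cis to the C12 methyl group), which is O-acetylated in the same flask before the α-methyl ketone can epimerise.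

Step 15
Reactants: 26 (1S,3S,3aR,4R,5R,7S,7aS)-5-methyl-3-(2-methylallyl)-1-[(S)-2-[(triethylsilyl)oxy]hex-5-en-2-yl]-7-[(R)-1-[(triisopropylsilyl)oxy]propan-2-yl]octahydroisobenzofuran-4-yl acetate
Product: 27 (1S,2S,3S,6Z,9S,10R,11R,12R,14S)-3,7,12-trimethyl-3-[(triethylsilyl)oxy]-14-[(R)-1-[(triisopropylsilyl)oxy]propan-2-yl]-2,9-epoxybicyclo[8.4.0]tetradec-6-en-11-yl acetate (cladiellane numbering)
Conditions: second-generation Grubbs catalyst RuCl2(=CHPh)(PCy3)(H2IMes) (10 mol%), CH2Cl2 (2 mM), 40 °C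
Reagents that add atoms: none
Why: Ring-closing metathesis between the monosubstituted and the 1,1-disubstituted alkene held cis on the tetrahydrofuran closes the nine-membered oxacycle, whose strain allows only the Z trisubstituted alkene.

Step 16
Reactants: 27 (1S,2S,3S,6Z,9S,10R,11R,12R,14S)-3,7,12-trimethyl-3-[(triethylsilyl)oxy]-14-[(R)-1-[(triisopropylsilyl)oxy]propan-2-yl]-2,9-epoxybicyclo[8.4.0]tetradec-6-en-11-yl acetate
Product: 28 (1S,2S,3S,6Z,9S,10R,11R,12R,14S)-3-hydroxy-14-[(R)-1-hydroxypropan-2-yl]-3,7,12-trimethyl-2,9-epoxybicyclo[8.4.0]tetradec-6-en-11-yl acetate (cladiellane numbering)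
Conditions: HF·pyridine, pyridine/THF, 0 °C → rt
Reagents that add atoms: none
Why: Fluoride-mediated cleavage of both silyl ethers frees the tertiary C3 and primary C16 hydroxyls without touching the acetate or any stereocenter.

Step 17
Reactants: 28 (1S,2S,3S,6Z,9S,10R,11R,12R,14S)-3-hydroxy-14-[(R)-1-hydroxypropan-2-yl]-3,7,12-trimethyl-2,9-epoxybicyclo[8.4.0]tetradec-6-en-11-yl acetate
Product: 30 target CNP0177382.3, via primary triflate 29 (not isolated)
Conditions: Tf2O, 2,6-lutidine, CH2Cl2, −78 → 0 °C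
Reagents that add atoms: none
Why: Selective triflation of the primary alcohol is followed by intramolecular Williamson-type SN2 displacement by the tertiary C3 hydroxyl (7-exo-tet), which closes the oxepane at a non-stereogenic carbon.

**Compound list**

1 | methyl (S)-3-hydroxy-2-methylpropanoate | COC(=O)[C@@H](C)CO | starting material
2 | methyl (S)-2-methyl-3-[(triisopropylsilyl)oxy]propanoate | COC(=O)[C@@H](C)CO[Si](C(C)C)(C(C)C)C(C)C | intermediate
3 | (S)-2-methyl-3-[(triisopropylsilyl)oxy]propanal | O=C[C@@H](C)CO[Si](C(C)C)(C(C)C)C(C)C | intermediate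
4 | (R)-1-methoxy-3-methyl-4-[(triisopropylsilyl)oxy]but-1-ene (E/Z mixture) | COC=C[C@@H](C)CO[Si](C(C)C)(C(C)C)C(C)C | intermediate
5 | (R)-3-methyl-4-[(triisopropylsilyl)oxy]butanal | O=CC[C@@H](C)CO[Si](C(C)C)(C(C)C)C(C)C | intermediate
6 | but-3-en-2-one | CC(=O)C=C | starting material
7 | (S)-5-oxo-2-[(R)-1-[(triisopropylsilyl)oxy]propan-2-yl]hexanal | O=C[C@@H](CCC(C)=O)[C@@H](C)CO[Si](C(C)C)(C(C)C)C(C)C | intermediate
8 | (R)-4-[(R)-1-[(triisopropylsilyl)oxy]propan-2-yl]cyclohex-2-en-1-one | O=C1C=C[C@@H](CC1)[C@@H](C)CO[Si](C(C)C)(C(C)C)C(C)C | intermediate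
9 | lithium (R)-4-[(R)-1-[(triisopropylsilyl)oxy]propan-2-yl]cyclohexa-1,5-dien-1-olate | [Li]OC1=CC[C@H](C=C1)[C@@H](C)CO[Si](C(C)C)(C(C)C)C(C)C | intermediate
10 | (4R,6R)-6-methyl-4-[(R)-1-[(triisopropylsilyl)oxy]propan-2-yl]cyclohex-2-en-1-one | O=C1C=C[C@@H](C[C@H]1C)[C@@H](C)CO[Si](C(C)C)(C(C)C)C(C)C | intermediate
11 | (1R,4R,6R)-6-methyl-4-[(R)-1-[(triisopropylsilyl)oxy]propan-2-yl]cyclohex-2-en-1-ol | O[C@H]1C=C[C@@H](C[C@H]1C)[C@@H](C)CO[Si](C(C)C)(C(C)C)C(C)C | intermediate
12 | (1R,4R,6R)-6-methyl-4-[(R)-1-[(triisopropylsilyl)oxy]propan-2-yl]cyclohex-2-en-1-yl N,N-diisopropylcarbamate | CC(C)N(C(C)C)C(=O)O[C@H]1C=C[C@@H](C[C@H]1C)[C@@H](C)CO[Si](C(C)C)(C(C)C)C(C)C | intermediate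
13 | (R)-(2-methyloxiran-2-yl)methanol | OC[C@]1(C)CO1 | starting material
14 | allylmagnesium chloride | C=CC[Mg]Cl | starting material
15 | (S)-2-methylhex-5-ene-1,2-diol | OC[C@](C)(CCC=C)O | intermediate
16 | (S)-2-methyl-1,2-bis[(triethylsilyl)oxy]hex-5-ene | CC[Si](CC)(CC)OC[C@](C)(CCC=C)O[Si](CC)(CC)CC | intermediate
17 | (S)-2-methyl-2-[(triethylsilyl)oxy]hex-5-enal | O=C[C@](C)(CCC=C)O[Si](CC)(CC)CC | intermediate
18 | (2-methylallyl)magnesium chloride | CC(=C)C[Mg]Cl | starting material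
19 | triethyl orthoformate | CCOC(OCC)OCC | starting material
20 | 4,4-diethoxy-2-methylbut-1-ene | CCOC(CC(C)=C)OCC | intermediate
21 | C11-lithio derivative of 12 (lithium in place of the carbinol hydrogen, retention) | CC(C)N(C(C)C)C(=O)O[C@@]1([Li])C=C[C@@H](C[C@H]1C)[C@@H](C)CO[Si](C(C)C)(C(C)C)C(C)C | intermediate
22 | C11-triisopropoxytitanium derivative of 12 (titanium on the face anti to the C14 side chain, inversion) | CC(C)N(C(C)C)C(=O)O[C@]1([Ti](OC(C)C)(OC(C)C)OC(C)C)C=C[C@@H](C[C@H]1C)[C@@H](C)CO[Si](C(C)C)(C(C)C)C(C)C | intermediate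
23 | (3S,4S,6R)-3-[(1S,2S)-1-hydroxy-2-methyl-2-[(triethylsilyl)oxy]hex-5-en-1-yl]-6-methyl-4-[(R)-1-[(triisopropylsilyl)oxy]propan-2-yl]cyclohex-1-en-1-yl N,N-diisopropylcarbamate | CC(C)N(C(C)C)C(=O)OC1=C[C@H]([C@@H](C[C@H]1C)[C@@H](C)CO[Si](C(C)C)(C(C)C)C(C)C)[C@H](O)[C@](C)(CCC=C)O[Si](CC)(CC)CC | intermediate
24 | (1S,3S,3aR,5R,7S,7aS)-5-methyl-3-(2-methylallyl)-1-[(S)-2-[(triethylsilyl)oxy]hex-5-en-2-yl]-7-[(R)-1-[(triisopropylsilyl)oxy]propan-2-yl]hexahydroisobenzofuran-4(1H)-one | O=C1[C@@H]2[C@H]([C@@H](C[C@H]1C)[C@@H](C)CO[Si](C(C)C)(C(C)C)C(C)C)[C@H](O[C@H]2CC(C)=C)[C@](C)(CCC=C)O[Si](CC)(CC)CC | intermediate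
25 | lithium alkoxide of the 11R alcohol derived from 24 | [Li]O[C@H]1[C@@H]2[C@H]([C@@H](C[C@H]1C)[C@@H](C)CO[Si](C(C)C)(C(C)C)C(C)C)[C@H](O[C@H]2CC(C)=C)[C@](C)(CCC=C)O[Si](CC)(CC)CC | intermediate
26 | (1S,3S,3aR,4R,5R,7S,7aS)-5-methyl-3-(2-methylallyl)-1-[(S)-2-[(triethylsilyl)oxy]hex-5-en-2-yl]-7-[(R)-1-[(triisopropylsilyl)oxy]propan-2-yl]octahydroisobenzofuran-4-yl acetate | CC(=O)O[C@H]1[C@@H]2[C@H]([C@@H](C[C@H]1C)[C@@H](C)CO[Si](C(C)C)(C(C)C)C(C)C)[C@H](O[C@H]2CC(C)=C)[C@](C)(CCC=C)O[Si](CC)(CC)CC | intermediate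
27 | (1S,2S,3S,6Z,9S,10R,11R,12R,14S)-3,7,12-trimethyl-3-[(triethylsilyl)oxy]-14-[(R)-1-[(triisopropylsilyl)oxy]propan-2-yl]-2,9-epoxybicyclo[8.4.0]tetradec-6-en-11-yl acetate (cladiellane numbering) | CC(=O)O[C@H]1[C@@H]2[C@H]([C@@H](C[C@H]1C)[C@@H](C)CO[Si](C(C)C)(C(C)C)C(C)C)[C@@H]3O[C@H]2C/C(C)=C\CC[C@]3(C)O[Si](CC)(CC)CC | intermediate
28 | (1S,2S,3S,6Z,9S,10R,11R,12R,14S)-3-hydroxy-14-[(R)-1-hydroxypropan-2-yl]-3,7,12-trimethyl-2,9-epoxybicyclo[8.4.0]tetradec-6-en-11-yl acetate (cladiellane numbering) | CC(=O)O[C@H]1[C@@H]2[C@H]([C@@H](C[C@H]1C)[C@@H](C)CO)[C@@H]3O[C@H]2C/C(C)=C\CC[C@]3(C)O | intermediate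
29 | C16 trifluoromethanesulfonate of 28 | CC(=O)O[C@H]1[C@@H]2[C@H]([C@@H](C[C@H]1C)[C@@H](C)COS(=O)(=O)C(F)(F)F)[C@@H]3O[C@H]2C/C(C)=C\CC[C@]3(C)O | intermediate
30 | target CNP0177382.3 | CC(=O)O[C@H]1[C@@H]2[C@@H]3[C@@H](C[C@H]1C)[C@@H](C)CO[C@@]1(C)CC/C=C(/C)C[C@@H]2O[C@@H]31 | target

**Step count and risks**

Total step count: 17. Longest linear sequence: 13 steps (steps 1–7, then 12–17).

Three steps most likely to fail:

Step 12. The C12 methyl group sits next to the carbanion carbon and on the face that titanium must take, so deprotonation or Li-to-Ti exchange may stall, and the anti selectivity at C2 is extrapolated from carbamates without this methyl group. The fallback leaves the methyl group out of the key step and brings it in late; it sets out from 8 and comes back at 24. Enone 8 is reduced under Luche conditions to (1R,4R)-4-[(R)-1-[(triisopropylsilyl)oxy]propan-2-yl]cyclohex-2-en-1-ol F1 and carbamoylated to the 12-demethyl carbamate F2. F2 is carried through the homoaldol addition to 17, giving the 12-demethyl adduct F3, and through the condensation with 20, giving the 12-demethyl ketone F4. α-Methylenation of F4 at the unhindered C12 (paraformaldehyde, N-methylanilinium trifluoroacetate, THF, reflux) gives the 12-methylene ketone F5. 1,4-Reduction of F5 with LiBH(sBu)3 at −78 °C forms the lithium enolate F6, and kinetic protonation from the convex face (2,6-di-tert-butylphenol, −78 °C) places the methyl group axial and gives 24.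

Step 13. The oxocarbenium ion may be intercepted by the neighbouring C3 silyl ether oxygen, acetal exchange at the hindered C2 hydroxyl may be slow, and the ketone can epimerise at C12 under Lewis acid. The fallback generates the same cation by segment coupling instead of intermolecular acetal exchange; it sets out from 23 and comes back at 24. The C2 hydroxyl of 23 is esterified with 3-methylbut-3-enoic acid (diisopropylcarbodiimide, DMAP) to the 3-methylbut-3-enoate ester F7. Reductive acetylation (iBu2AlH, −78 °C; then Ac2O, pyridine, DMAP) gives the α-acetoxy ether F8. BF3·OEt2 at −78 °C ionises F8, and the enol carbamate closes the tetrahydrofuran to give 24.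

Step 15. Closing a nine-membered ring with a trisubstituted alkene next to the bulky C3 silyl ether may lose to dimerisation. The fallback changes the ring order so that metathesis runs on a preorganised tetracycle; it sets out from 26 and comes back at 30. Desilylation of 26 with HF·pyridine gives the diol diene F9. Tf2O and 2,6-lutidine convert F9 to the primary triflate F10, which cyclises to the oxepane diene F11. Ring-closing metathesis of F11 with the second-generation Grubbs catalyst then gives 30 directly.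

**Further compounds**

F1 | step 12 | (1R,4R)-4-[(R)-1-[(triisopropylsilyl)oxy]propan-2-yl]cyclohex-2-en-1-ol | O[C@H]1C=C[C@@H](CC1)[C@@H](C)CO[Si](C(C)C)(C(C)C)C(C)C
F2 | step 12 | 12-demethyl analogue of 12 | CC(C)N(C(C)C)C(=O)O[C@H]1C=C[C@@H](CC1)[C@@H](C)CO[Si](C(C)C)(C(C)C)C(C)C
F3 | step 12 | 12-demethyl analogue of 23 | CC(C)N(C(C)C)C(=O)OC1=C[C@H]([C@@H](CC1)[C@@H](C)CO[Si](C(C)C)(C(C)C)C(C)C)[C@H](O)[C@](C)(CCC=C)O[Si](CC)(CC)CC
F4 | step 12 | 12-demethyl analogue of 24 | O=C1[C@@H]2[C@H]([C@@H](CC1)[C@@H](C)CO[Si](C(C)C)(C(C)C)C(C)C)[C@H](O[C@H]2CC(C)=C)[C@](C)(CCC=C)O[Si](CC)(CC)CC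
F5 | step 12 | 12-methylene analogue of 24 | O=C1[C@@H]2[C@H]([C@@H](CC1=C)[C@@H](C)CO[Si](C(C)C)(C(C)C)C(C)C)[C@H](O[C@H]2CC(C)=C)[C@](C)(CCC=C)O[Si](CC)(CC)CC
F6 | step 12 | lithium C11–C12 enolate of 24 | [Li]OC1=C(C)C[C@@H]([C@@H](C)CO[Si](C(C)C)(C(C)C)C(C)C)[C@@H]2[C@H](O[C@@H](CC(C)=C)[C@H]12)[C@](C)(CCC=C)O[Si](CC)(CC)CC
F7 | step 13 | C2 3-methylbut-3-enoate ester of 23 | CC(C)N(C(C)C)C(=O)OC1=C[C@H]([C@@H](C[C@H]1C)[C@@H](C)CO[Si](C(C)C)(C(C)C)C(C)C)[C@H](OC(=O)CC(C)=C)[C@](C)(CCC=C)O[Si](CC)(CC)CC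
F8 | step 13 | C2 1-acetoxy-3-methylbut-3-enyl ether of 23 (acetal epimers) | CC(C)N(C(C)C)C(=O)OC1=C[C@H]([C@@H](C[C@H]1C)[C@@H](C)CO[Si](C(C)C)(C(C)C)C(C)C)[C@H](OC(CC(C)=C)OC(C)=O)[C@](C)(CCC=C)O[Si](CC)(CC)CC
F9 | step 15 | bis-desilylated 26 (C3,C16 diol diene) | CC(=O)O[C@H]1[C@@H]2[C@H]([C@@H](C[C@H]1C)[C@@H](C)CO)[C@H](O[C@H]2CC(C)=C)[C@](C)(CCC=C)O
F10 | step 15 | C16 trifluoromethanesulfonate of F9 | CC(=O)O[C@H]1[C@@H]2[C@H]([C@@H](C[C@H]1C)[C@@H](C)COS(=O)(=O)C(F)(F)F)[C@H](O[C@H]2CC(C)=C)[C@](C)(CCC=C)O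
F11 | step 15 | oxepane diene (target skeleton lacking the C6–C7 ring bond, with but-3-enyl on C3 and 2-methylallyl on C9) | CC(=O)O[C@H]1[C@@H]2[C@@H]3[C@@H](C[C@H]1C)[C@@H](C)CO[C@@](C)(CCC=C)[C@H]3O[C@H]2CC(C)=C
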